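**Retrosynthetic overview**
- The target is the free-phenol form of a MOM-protected (S)-carbinol. That carbinol comes from enantioselective CBS reduction of a 3-aroyl butenolide, which is the only stereocentre.
- The 3-aroyl butenolide comes from a late carbonylative Suzuki coupling of two large fragments: a 3-bromo-4-aryl-5-(Z)-arylidene butenolide and the 3,5-dibromo-4-methoxyphenyl boronic acid.
- The bromobutenolide comes from commercial 3,4-dibromofuranone by C4-selective Suzuki coupling and then a Z-selective vinylogous aldol condensation with an aryl aldehyde.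
- No ring is built in the route: the butenolide is purchased and all three arenes come from 4-iodophenol, with the aryl groups attached in the order C4, C5, C3.

Assumptions: the Z-arylidene in the SMILES is the thermodynamic isomer, and MOM is used for both phenols.

---

**Step 1**
Reactants: 1, 4-iodophenol
Product: 2, 2-bromo-4-iodophenol
Conditions: NBS (1.0 equiv), i-Pr2NH (0.1 equiv), CH2Cl2, 0 °C → rt
Reagents that add atoms: NBS, O=C1CCC(=O)N1Br (adds Br)
Why: Electrophilic bromination occurs ortho to the OH, because the para position is blocked by iodine.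

**Step 2**
Reactants: 2
Product: 3, 2-bromo-4-iodo-1-(methoxymethoxy)benzene
Conditions: MOMCl, i-Pr2NEt, CH2Cl2, 0 °C → rt
Reagents that add atoms: MOMCl, ClCOC (adds CH2OCH3)
Why: Acetal protection of the phenol makes it compatible with Grignard exchange, Pd couplings and hydride reduction.

**Step 3**
Reactants: 3
Product: 4, (3-bromo-4-(methoxymethoxy)phenyl)boronic acid
Conditions: i-PrMgCl·LiCl (1.1 equiv), THF, −20 °C, 1 h; then B(OMe)3, −20 °C → rt; aq. NH4Cl
Reagents that add atoms: trimethyl borate, COB(OC)OC (adds B(OH)2 after hydrolysis)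
Why: I/Mg exchange is far faster than Br/Mg exchange, so only the iodide is metalated, and the aryl Grignard is then trapped as the boronate (Knochel exchange, borylation).

**Step 4**
Reactants: 3
Product: 5, 3-bromo-4-(methoxymethoxy)benzaldehyde
Conditions: i-PrMgCl·LiCl, THF, −20 °C; then DMF, −20 °C → rt; aq. NH4Cl
Reagents that add atoms: DMF, CN(C)C=O (adds CHO)
Why: The same chemoselective I/Mg exchange gives the aryl Grignard, which is formylated (Bouveault formylation).

**Step 5**
Reactants: 1, 4-iodophenol
Product: 6, 2,6-dibromo-4-iodophenol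
Conditions: NBS (2.2 equiv), i-Pr2NH (0.1 equiv), CH2Cl2, 0 °C → rt
Reagents that add atoms: NBS, O=C1CCC(=O)N1Br (adds 2 Br)
Why: Both positions ortho to the OH are brominated (electrophilic aromatic substitution), and the mild NBS/amine system avoids bromodeiodination.

**Step 6**
Reactants: 6
Product: 7, 2,6-dibromo-4-iodoanisole
Conditions: MeI (1.5 equiv), K2CO3, acetone, 50 °C
Reagents that add atoms: MeI, CI (adds CH3)
Why: Williamson O-methylation installs the permanent aryl methyl ether of the target.

**Step 7**
Reactants: 7
Product: 8, (3,5-dibromo-4-methoxyphenyl)boronic acid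
Conditions: i-PrMgCl·LiCl, THF, −20 °C; then B(OMe)3, −20 °C → rt; aq. NH4Cl
Reagents that add atoms: trimethyl borate, COB(OC)OC (adds B(OH)2)
Why: Selective I/Mg exchange followed by borylation, as in Step 3; the two bromines are meta to the metalated carbon and survive.

**Step 8**
Reactants: 9, 3,4-dibromofuran-2(5H)-one; 4
Product: 10, 3-bromo-4-[3-bromo-4-(methoxymethoxy)phenyl]furan-2(5H)-one
Conditions: Pd(PPh3)4 (5 mol %), Ag2CO3 (1.5 equiv), toluene, 70 °C
Reagents that add atoms: none
Why: In Suzuki–Miyaura coupling the β-bromide (C4) of the bromoenoate undergoes oxidative addition faster than the α-bromide (C3), and the mild Ag2CO3 conditions avoid decomposition of the acidic lactone.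

**Step 9**
Reactants: 10; 5
Product: 11, (5Z)-3-bromo-4-[3-bromo-4-(methoxymethoxy)phenyl]-5-[3-bromo-4-(methoxymethoxy)benzylidene]furan-2(5H)-one
Conditions: 5 (1.3 equiv), DBU (1.5 equiv), CH2Cl2, 0 °C; then Ac2O (3 equiv), rt
Reagents that add atoms: none
Why: Deprotonation at C5 gives a dienolate that undergoes vinylogous aldol addition to the aldehyde; acetylation and E1cB elimination then give the arylidene, and the Z isomer (aryl syn to ring O, away from the C4 aryl) is favoured sterically (Knoevenagel-type condensation).

**Step 10**
Reactants: 11; 8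
Product: 12, (5Z)-3-(3,5-dibromo-4-methoxybenzoyl)-4-[3-bromo-4-(methoxymethoxy)phenyl]-5-[3-bromo-4-(methoxymethoxy)benzylidene]furan-2(5H)-one
Conditions: PdCl2(PPh3)2 (5 mol %), PPh3 (10 mol %), K2CO3 (3 equiv), CO (5 atm), anisole, 80 °C
Reagents that add atoms: carbon monoxide, [C-]#[O+] (adds the ketone C=O)
Why: In carbonylative Suzuki–Miyaura coupling the electron-poor vinyl bromide adds to Pd much faster than the hindered, electron-rich aryl bromides, then CO inserts and transmetalation with 8 and reductive elimination give the diaryl-type enone that joins the two large fragments.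

**Step 11**
Reactants: 12
Product: 13, (5Z)-3-[(S)-(3,5-dibromo-4-methoxyphenyl)(hydroxy)methyl]-4-[3-bromo-4-(methoxymethoxy)phenyl]-5-[3-bromo-4-(methoxymethoxy)benzylidene]furan-2(5H)-one
Conditions: Me-CBS (0.2 equiv, the enantiomer that gives 13), BH3·SMe2 (0.8 equiv), THF, −30 °C, 3 h; MeOH quench
Reagents that add atoms: none (borane only adds H)
Why: In Corey–Bakshi–Shibata reduction the catalyst-bound borane delivers hydride to one face of the ketone, set by the size difference between the hindered tetrasubstituted butenolide C3 and the unhindered aryl group; the catalyst enantiomer is chosen to give the (S)-alcohol, and Lewis-acid activation gives 1,2-reduction rather than conjugate reduction.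

**Step 12**
Reactants: 13
Product: 14, target, (5Z)-3-[(S)-(3,5-dibromo-4-methoxyphenyl)(hydroxy)methyl]-4-(3-bromo-4-hydroxyphenyl)-5-(3-bromo-4-hydroxybenzylidene)furan-2(5H)-one
Conditions: 3 M HCl, THF/MeOH (2:1), 40 °C, 6 h
Reagents that add atoms: none
Why: Acid hydrolysis removes both MOM acetals; the carbinol is deactivated toward ionisation by the electron-poor aryl and the acceptor-substituted alkene, so the stereocentre is not touched, and the aryl bromides, aryl methyl ether, lactone and Z-alkene are stable.

---

**Compound list**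

1 | 4-iodophenol | Oc1ccc(I)cc1 | starting material
2 | 2-bromo-4-iodophenol | Oc1ccc(I)cc1Br | intermediate
3 | 2-bromo-4-iodo-1-(methoxymethoxy)benzene | COCOc1ccc(I)cc1Br | intermediate
4 | (3-bromo-4-(methoxymethoxy)phenyl)boronic acid | COCOc1ccc(B(O)O)cc1Br | intermediate
5 | 3-bromo-4-(methoxymethoxy)benzaldehyde | COCOc1ccc(C=O)cc1Br | intermediate
6 | 2,6-dibromo-4-iodophenol | Oc1c(Br)cc(I)cc1Br | intermediate
7 | 2,6-dibromo-4-iodoanisole | COc1c(Br)cc(I)cc1Br | intermediate
8 | (3,5-dibromo-4-methoxyphenyl)boronic acid | COc1c(Br)cc(B(O)O)cc1Br | intermediate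
9 | 3,4-dibromofuran-2(5H)-one | O=C1OCC(Br)=C1Br | starting material
10 | 3-bromo-4-[3-bromo-4-(methoxymethoxy)phenyl]furan-2(5H)-one | COCOc1ccc(cc1Br)C1=C(Br)C(=O)OC1 | intermediate
11 | (5Z)-3-bromo-4,5-diaryl(idene)furanone, bis-MOM | BrC1=C(c2ccc(OCOC)c(Br)c2)/C(=C/c2ccc(OCOC)c(Br)c2)OC1=O | intermediate
12 | (5Z)-3-aroyl-4-aryl-5-arylidene furanone, bis-MOM | COc1c(Br)cc(cc1Br)C(=O)C1=C(c2ccc(OCOC)c(Br)c2)/C(=C/c2ccc(OCOC)c(Br)c2)OC1=O | intermediate
13 | (S)-carbinol, bis-MOM | COc1c(Br)cc(cc1Br)[C@H](O)C1=C(c2ccc(OCOC)c(Br)c2)/C(=C/c2ccc(OCOC)c(Br)c2)OC1=O | intermediate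
14 | target | COc1c(Br)cc([C@H](O)C2=C(c3ccc(O)c(Br)c3)/C(=C/c3ccc(O)c(Br)c3)OC2=O)cc1Br | target

**Totals:** 12 steps in total. The longest linear sequence is 8 steps (Steps 1, 2, 3, 8, 9, 10, 11, 12), which is exactly two thirds of the total.

**Three steps most likely to fail**
1. **Step 11 (CBS reduction):** the ee may be modest because the ketone is flanked by two aryl-type groups, and the catalyst enantiomer has to be fixed in a first screen. Fallback: reduce 12 non-selectively with NaBH4/CeCl3, then resolve the racemic alcohol enzymatically (a lipase chosen to leave the (S)-alcohol unreacted, vinyl acetate) and hydrolyse the acetate of the unwanted enantiomer.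
2. **Step 10 (carbonylative Suzuki):** the direct non-carbonylative 3-aryl coupling or oxidative addition into aryl bromides may compete. Fallback: change the C3 installation to Nozaki–Hiyama–Kishi coupling of 11 with 3,5-dibromo-4-methoxybenzaldehyde (CrCl2/NiCl2), then Dess–Martin oxidation to ketone 12.
3. **Step 9 (Z-selective vinylogous aldol condensation):** competing aldehyde decomposition or E/Z mixtures. Fallback: convert 10 to its 2-silyloxyfuran (TBSOTf, Et3N) and run a BF3-promoted vinylogous Mukaiyama aldol with 5, then dehydrate (Ac2O, DBU) and photo- or iodine-equilibrate to Z.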